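## Retrosynthetic overview

- Chondrillin has one ring, a 3,6-dihydro-1,2-dioxine (ring atoms O1, O2, C3, C4, C5, C6; C3 bears CH2CO2Me, C6 bears OMe and hexadecyl). It is closed in the last step by the C3–C4 bond, in a chiral-acid-catalysed, vinylsilane-terminated peroxycarbenium cyclisation of an acyclic bis-acetal peroxide without defined stereocentres.
- Enabling feature: C3 is bonded to O2 of the peroxide bridge, so a methoxy leaving group on C3 turns it into a peroxycarbenium carbon. C4=C5 is the cis ring alkene, so C4 can arrive as the ipso carbon of a Z-vinylsilane held in reach through C5–C6–O1–O2. The C6 peroxyketal is configurationally mobile under acid, so it can follow C3.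
- The acyclic peroxide comes from acid-catalysed transketalisation of a Z-vinylsilane dimethyl ketal with an α-methoxy hydroperoxide, itself made by ozonolysis of a symmetric unsaturated diester in methanol.
- The vinylsilane ketal comes from heptadecanoyl chloride and ethynyltrimethylsilane by acyl Sonogashira coupling, aprotic ketalisation and Lindlar semihydrogenation.

Key step: step 6

Assumption: the sense of induction of the chiral acid cannot be read from precedent; the catalyst enantiomer that delivers 3R is meant.

## Route

Step 1
Reactants: 1 heptadecanoyl chloride; 2 ethynyltrimethylsilane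
Product: 3 1-(trimethylsilyl)nonadec-1-yn-3-one
Conditions: PdCl2(PPh3)2 (2 mol %), CuI (4 mol %), Et3N (1.3 equiv), THF, 20 °C
Reagents that add atoms: none
Why: Acyl Sonogashira coupling of an acid chloride with a terminal alkyne gives the silyl ynone directly; no stereocentre is formed.

Step 2
Reactants: 3 1-(trimethylsilyl)nonadec-1-yn-3-one
Product: 4 (3,3-dimethoxynonadec-1-yn-1-yl)trimethylsilane
Conditions: MeOSiMe3 (2.5 equiv), Me3SiOTf (5 mol %), CH2Cl2, −78 → −20 °C; pyridine, then aq. NaHCO3
Reagents that add atoms: methoxytrimethylsilane, CO[Si](C)(C)C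
Why: Noyori ketalisation under aprotic conditions should convert the conjugated ketone into its dimethyl ketal without conjugate addition of methanol, driven by formation of the disiloxane; no stereocentre is formed.

Step 3
Reactants: 4 (3,3-dimethoxynonadec-1-yn-1-yl)trimethylsilane
Product: 5 [(1Z)-3,3-dimethoxynonadec-1-en-1-yl]trimethylsilane
Conditions: H2 (1 atm), Pd/CaCO3 poisoned with Pb(OAc)2 (Lindlar catalyst), quinoline, hexane, 20 °C
Reagents that add atoms: none
Why: Lindlar semihydrogenation adds H2 syn to the silylalkyne and should give the Z-vinylsilane, with silicon cis to the ketal carbon as the later ring closure requires; the ketal is inert.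

Step 4
Reactants: 6 dimethyl (E)-hex-3-enedioate
Product: 9 methyl 3-hydroperoxy-3-methoxypropanoate (racemic), via primary ozonide 7 (not isolated), via carbonyl oxide 8 (not isolated)
Conditions: O3, CH2Cl2–MeOH 4:1, −78 °C; N2 purge; concentration below 20 °C; rapid SiO2 chromatography
Reagents that add atoms: ozone, [O-][O+]=O; methanol, CO
Why: Criegee ozonolysis in methanol traps the carbonyl oxide as the α-methoxy hydroperoxide, and the symmetric alkene gives a single hydroperoxide; its stereocentre forms racemic and is erased in step 6.

Step 5
Reactants: 5 [(1Z)-3,3-dimethoxynonadec-1-en-1-yl]trimethylsilane; 9 methyl 3-hydroperoxy-3-methoxypropanoate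
Product: 10 methyl 3-methoxy-3-({(1Z)-3-methoxy-1-(trimethylsilyl)nonadec-1-en-3-yl}peroxy)propanoate (mixture of stereoisomers)
Conditions: pyridinium p-toluenesulfonate (5 mol %), 5 Å MS, CH2Cl2, 0 °C; Et3N; filtration through Et3N-deactivated SiO2
Reagents that add atoms: none
Why: Acid-catalysed transketalisation with a hydroperoxide: the tertiary allylic ketal of 5 ionises far more readily than the ester-deactivated secondary acetal of 9, the O–H of 9 captures the oxocarbenium ion, and the sieves remove methanol; the new ketal centre forms without control and both centres of 10 are reset in step 6.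

Step 6
Reactants: 10 methyl 3-methoxy-3-({(1Z)-3-methoxy-1-(trimethylsilyl)nonadec-1-en-3-yl}peroxy)propanoate
Product: 12 chondrillin [methyl 2-((3R,6S)-6-hexadecyl-6-methoxy-3,6-dihydro-1,2-dioxin-3-yl)acetate], via peroxycarbenium ion 11 (not isolated)
Conditions: IDPi acid HN[P(=NSO2CF3)(O,O′-binaphthyldiyl-Ar2)]2 from 3,3′-bis[3,5-bis(trifluoromethyl)phenyl]-1,1′-bi-2-naphthol (5 mol %, enantiomer giving the (3R)-dioxine), CH2Cl2–methylcyclohexane 1:1, −78 → −50 °C; Et3N at −78 °C
Reagents that add atoms: none
Why: Proposed new method: the chiral acid (after the first turnover its silyl ester Me3Si–X*) removes the C3 methoxy group of 10 as MeOSiMe3 to give peroxycarbenium ion 11 paired with the confined anion X*−, the ipso carbon C4 of the Z-vinylsilane attacks C3 through a β-silyl-stabilised transition structure, and transfer of Me3Si+ to X*− regenerates the catalyst; the closest known reaction types are the vinylsilane-terminated oxocarbenium (silyl-Prins) cyclisation to 3,6-dihydro-2H-pyrans, the Lewis-acid allylation of peroxyacetals through peroxycarbenium ions, and confined-acid-catalysed asymmetric additions to oxocarbenium ions. The 1,2-dioxine ring closes in 6-endo-trig fashion, with both the C4=C5 and the C3=O2+ π bonds inside the forming ring, and the Z alkene becomes the cis ring alkene. C3 is set under catalyst control, the chiral anion shielding one face of the cation. C6 is not fixed in 10: its epimers interconvert under the acid by reversible loss and return of methoxide, and closure is expected through the chair with OMe axial at C6 (anomeric effect; the smaller group sits syn-axial to the departing silyl group), hexadecyl equatorial and the C3 side chain axial (syn geometry of the peroxycarbenium ion, as preferred by alkyl carbonyl oxides, and anti to the axial silyl group), which is the 3R,6S array with OMe trans to CH2CO2Me. The step needs productive ionisation at the less labile acetal carbon C3 and not at the ketal carbon C6; loss of methoxide from C6 is degenerate and loss of the peroxy group is the reverse of step 5, so both are reversible, while only the C3 cation has the vinylsilane in reach for an irreversible closure that also relieves the A(1,3) strain of the Z-vinylsilane next to the quaternary carbon. Quenching with Et3N at low temperature should keep the product ketal from re-ionising.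

## Compound list

1 | heptadecanoyl chloride | CCCCCCCCCCCCCCCCC(=O)Cl | starting material
2 | ethynyltrimethylsilane | C#C[Si](C)(C)C | starting material
3 | 1-(trimethylsilyl)nonadec-1-yn-3-one | CCCCCCCCCCCCCCCCC(=O)C#C[Si](C)(C)C | intermediate
4 | (3,3-dimethoxynonadec-1-yn-1-yl)trimethylsilane | CCCCCCCCCCCCCCCCC(OC)(OC)C#C[Si](C)(C)C | intermediate
5 | [(1Z)-3,3-dimethoxynonadec-1-en-1-yl]trimethylsilane | CCCCCCCCCCCCCCCCC(OC)(OC)/C=C\[Si](C)(C)C | intermediate
6 | dimethyl (E)-hex-3-enedioate | COC(=O)C/C=C/CC(=O)OC | starting material
7 | primary ozonide, dimethyl 2,2′-(1,2,3-trioxolane-4,5-diyl)diacetate (trans, racemic, one enantiomer drawn) | COC(=O)C[C@H]1OOO[C@@H]1CC(=O)OC | intermediate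
8 | carbonyl oxide, methyl 3-oxopropanoate O-oxide | COC(=O)CC=[O+][O-] | intermediate
9 | methyl 3-hydroperoxy-3-methoxypropanoate (racemic) | COC(=O)CC(OC)OO | intermediate
10 | methyl 3-methoxy-3-({(1Z)-3-methoxy-1-(trimethylsilyl)nonadec-1-en-3-yl}peroxy)propanoate (stereoisomer mixture at both acetal carbons) | CCCCCCCCCCCCCCCCC(OC)(/C=C\[Si](C)(C)C)OOC(OC)CC(=O)OC | intermediate
11 | peroxycarbenium ion formed from 10 by loss of the C3 methoxy group (cation; counter-ion is the catalyst anion) | CCCCCCCCCCCCCCCCC(OC)(/C=C\[Si](C)(C)C)O[O+]=CCC(=O)OC | intermediate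
12 | chondrillin, methyl 2-[(3R,6S)-6-hexadecyl-6-methoxy-3,6-dihydro-1,2-dioxin-3-yl]acetate | CCCCCCCCCCCCCCCC[C@@]1(OC)C=C[C@@H](CC(=O)OC)OO1 | target

## Step count and risks

Total steps: 6. Longest linear sequence: 5 (steps 1, 2, 3, 5, 6); step 4 is a one-step side branch.

Steps most likely to fail:

Step 6 (Proposed new method). What may go wrong: ionisation at the ketal carbon C6 with loss of the peroxy fragment could outrun productive ionisation at C3, or the ring could close without facial control at C3 or without the expected relay to C6; the syn-peroxycarbenium argument for the axial side chain is the least secure part of the model. The fallback uses known chemistry and closes the ring at the O2–C3 bond instead. It sets out from 5 and comes back at 12. Iododesilylation of 5 with N-iodosuccinimide (MeCN, 0 °C, retention of geometry) would give (1Z)-1-iodo-3,3-dimethoxynonadec-1-ene F1. Heck coupling of F1 with methyl acrylate under Jeffery conditions (Pd(OAc)2, Bu4NCl, K2CO3, DMF, 20 °C) would give methyl (2E,4Z)-6,6-dimethoxydocosa-2,4-dienoate F2. Exchange of one methoxy group for hydroperoxide (ethereal H2O2, pyridinium p-toluenesulfonate cat., 0 °C) would give methyl (2E,4Z)-6-hydroperoxy-6-methoxydocosa-2,4-dienoate F3. Intramolecular conjugate addition of the hydroperoxide to the enoate (Et2NH, CF3CH2OH, 20 °C; 6-exo-trig at C3) would then close the dioxine. This would give 12 as a racemate with its enantiomer F4, together with the racemic C6 epimer F5. 12 would be isolated by chromatography on a chiral stationary phase, and F5 could be re-equilibrated at C6 with acid in methanol and resubmitted.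

Step 5. What may go wrong: the exchange is an equilibrium, so a second exchange to the bis-peroxy ketal, reversal during work-up, or acid-promoted protodesilylation or Z-to-E isomerisation of the strained vinylsilane could erode 10. The fallback replaces the equilibrium by an irreversible addition. It sets out from 5 and comes back at 10. Elimination of methanol from 5 with Me3SiOTf and i-Pr2NEt (CH2Cl2, −20 °C) would give the 2-methoxy diene [(1Z)-3-methoxynonadeca-1,3-dien-1-yl]trimethylsilane F6. Markovnikov addition of hydroperoxide 9 to this enol ether (pyridinium p-toluenesulfonate cat., CH2Cl2, −20 °C) would give 10.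

Step 3. What may go wrong: over-reduction to the alkylsilane, or stalling because the alkyne is flanked by SiMe3 and a quaternary ketal carbon. The fallback replaces catalytic hydrogenation by a stoichiometric syn hydrometalation that cannot over-reduce. It sets out from 4 and comes back at 5. Hydrozirconation of 4 with Cp2Zr(H)Cl (THF, 20 °C) would give the α-silyl alkenylzirconocene chloride F7 (zirconium cis to the vinyl hydrogen). Protonolysis with water, with retention, would give 5.

## Further compounds

F1 | step 6 | (1Z)-1-iodo-3,3-dimethoxynonadec-1-ene | CCCCCCCCCCCCCCCCC(OC)(OC)/C=C\I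
F2 | step 6 | methyl (2E,4Z)-6,6-dimethoxydocosa-2,4-dienoate | CCCCCCCCCCCCCCCCC(OC)(OC)/C=C\C=C\C(=O)OC
F3 | step 6 | methyl (2E,4Z)-6-hydroperoxy-6-methoxydocosa-2,4-dienoate (racemic) | CCCCCCCCCCCCCCCCC(OC)(OO)/C=C\C=C\C(=O)OC
F4 | step 6 | enantiomer of 12, methyl 2-[(3S,6R)-6-hexadecyl-6-methoxy-3,6-dihydro-1,2-dioxin-3-yl]acetate | CCCCCCCCCCCCCCCC[C@]1(OC)C=C[C@H](CC(=O)OC)OO1
F5 | step 6 | C6 epimer of 12, methyl 2-[(3R*,6R*)-6-hexadecyl-6-methoxy-3,6-dihydro-1,2-dioxin-3-yl]acetate (racemic, 3R,6R drawn) | CCCCCCCCCCCCCCCC[C@]1(OC)C=C[C@@H](CC(=O)OC)OO1
F6 | step 5 | [(1Z)-3-methoxynonadeca-1,3-dien-1-yl]trimethylsilane (enol ether geometry not defined) | CCCCCCCCCCCCCCCC=C(OC)/C=C\[Si](C)(C)C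
F7 | step 3 | chloro[(1E)-3,3-dimethoxy-1-(trimethylsilyl)nonadec-1-en-1-yl]zirconocene, Cp2Zr(Cl)–C(SiMe3)=CH–C(OMe)2C16H33 with SiMe3 cis to the ketal carbon (cyclopentadienyl rings drawn σ-bonded) | CCCCCCCCCCCCCCCCC(OC)(OC)/C=C(\[Si](C)(C)C)[Zr](Cl)(C1C=CC=C1)C1C=CC=C1
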